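The route rests on disconnecting the O-3'–C-11 bond of ring D. C-11 is benzylic to ring E and para to its free 4-hydroxyl, so acid should turn either C-11 carbinol epimer into a para-quinone methide, to which the ring B phenol O-3' (ortho to the O-4'–C-10 ether) adds reversibly. One operation thus closes ring D, creates C-11 and funnels both epimers into the trans (10S,11S) benzodioxane aldehyde, steered only by C-10, which comes from (R)-glycerate by Mitsunobu inversion. The cyclisation substrate is a β-aryl ether carbinol whose ring B formyl group is held as a dioxolane and whose primary hydroxyl as a silyl ether, both released by the same acid.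

Key step: step 8

Assumption: flavonolignan numbering is used (C-10 carries the hydroxymethyl group, C-11 carries ring E, O-3' and O-4' are the ring B oxygens), and benzyl ethers 4, 8 and 16 are taken as catalogue compounds.

Step 1
Reactants: 1 methyl (R)-2,2-dimethyl-1,3-dioxolane-4-carboxylate
Product: 2 methyl (R)-2,3-dihydroxypropanoate
Conditions: Amberlyst 15 (H+ form), MeOH, rt
Reagents that add atoms: none
Why: Acid-catalysed transacetalisation (acetonide methanolysis) frees the 1,2-diol without touching the methyl ester, and the C-2 stereocentre has no pathway for inversion under these conditions.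

Step 2
Reactants: 2 methyl (R)-2,3-dihydroxypropanoate
Product: 3 methyl (R)-3-[(tert-butyldimethylsilyl)oxy]-2-hydroxypropanoate
Conditions: TBSCl, imidazole, CH2Cl2, 0 °C
Reagents that add atoms: tert-butyldimethylsilyl chloride, CC(C)(C)[Si](C)(C)Cl
Why: Selective silylation of the primary hydroxyl, since the hindered silyl chloride reacts at the unhindered C-3 hydroxyl much faster than at the secondary hydroxyl next to the ester, which stays free for step 3.

Step 3
Reactants: 3 methyl (R)-3-[(tert-butyldimethylsilyl)oxy]-2-hydroxypropanoate; 4 3-(benzyloxy)-4-hydroxybenzaldehyde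
Product: 5 methyl (S)-2-[2-(benzyloxy)-4-formylphenoxy]-3-[(tert-butyldimethylsilyl)oxy]propanoate
Conditions: PPh3, DIAD, THF, 0 °C → rt
Reagents that add atoms: none
Why: Mitsunobu etherification, in which the acidic 4-hydroxyl of 4 (para to the formyl group) displaces the alkoxyphosphonium of the α-hydroxy ester in an SN2 step, so C-2 inverts from R to S and becomes C-10 (S) of the target.

Step 4
Reactants: 5 methyl (S)-2-[2-(benzyloxy)-4-formylphenoxy]-3-[(tert-butyldimethylsilyl)oxy]propanoate
Product: 6 methyl (S)-2-[2-(benzyloxy)-4-(1,3-dioxolan-2-yl)phenoxy]-3-[(tert-butyldimethylsilyl)oxy]propanoate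
Conditions: TMSOCH2CH2OTMS, TMSOTf (cat.), CH2Cl2, −78 → −20 °C; pyridine quench
Reagents that add atoms: 1,2-bis(trimethylsilyloxy)ethane, C[Si](C)(C)OCCO[Si](C)(C)C
Why: Noyori acetalisation under aprotic catalysis masks the ring B aldehyde, which would otherwise compete with the ester in steps 5 and 6, and it spares the silyl ether, the benzyl ether and the α-stereocentre.

Step 5
Reactants: 6 methyl (S)-2-[2-(benzyloxy)-4-(1,3-dioxolan-2-yl)phenoxy]-3-[(tert-butyldimethylsilyl)oxy]propanoate
Product: 7 (S)-2-[2-(benzyloxy)-4-(1,3-dioxolan-2-yl)phenoxy]-3-[(tert-butyldimethylsilyl)oxy]propanal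
Conditions: i-Bu2AlH, CH2Cl2, −78 °C; MeOH, aq. KNaC4H4O6 (potassium sodium tartrate)
Reagents that add atoms: none
Why: Partial ester reduction with diisobutylaluminium hydride should stop at the chelated aluminium hemiacetal, which gives the aldehyde on work-up, while the dioxolane and both ethers are inert and the crude aldehyde is used at once to avoid enolisation at C-2.

Step 6
Reactants: 7 (S)-2-[2-(benzyloxy)-4-(1,3-dioxolan-2-yl)phenoxy]-3-[(tert-butyldimethylsilyl)oxy]propanal; 8 1-(benzyloxy)-4-bromo-2-methoxybenzene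
Product: 10 (2S)-2-[2-(benzyloxy)-4-(1,3-dioxolan-2-yl)phenoxy]-1-[4-(benzyloxy)-3-methoxyphenyl]-3-[(tert-butyldimethylsilyl)oxy]propan-1-ol as a mixture of C-1 epimers, via arylmagnesium bromide 9 (not isolated)
Conditions: 8, Mg, THF, 40 °C; then 7, THF, −78 → 0 °C; H2O quench
Reagents that add atoms: none
Why: Grignard addition of the aryl nucleophile to the aldehyde builds the C-11–ring E bond, and the carbinol centre forms without useful control, which is acceptable because step 8 converges both epimers.

Step 7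
Reactants: 10 (2S)-2-[2-(benzyloxy)-4-(1,3-dioxolan-2-yl)phenoxy]-1-[4-(benzyloxy)-3-methoxyphenyl]-3-[(tert-butyldimethylsilyl)oxy]propan-1-ol
Product: 11 (2S)-3-[(tert-butyldimethylsilyl)oxy]-2-[4-(1,3-dioxolan-2-yl)-2-hydroxyphenoxy]-1-(4-hydroxy-3-methoxyphenyl)propan-1-ol as a mixture of C-1 epimers
Conditions: H2 (1 atm), Pd/C, EtOAc, rt
Reagents that add atoms: none
Why: Catalytic hydrogenolysis cleaves the two phenolic benzyl ethers rapidly, while in neutral ethyl acetate the benzylic carbinol, the dioxolane and the silyl ether are expected to survive, as in the debenzylation of phenolic β-aryl ether models.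

Step 8
Reactants: 11 (2S)-3-[(tert-butyldimethylsilyl)oxy]-2-[4-(1,3-dioxolan-2-yl)-2-hydroxyphenoxy]-1-(4-hydroxy-3-methoxyphenyl)propan-1-ol
Product: 14 (2S,3S)-3-(4-hydroxy-3-methoxyphenyl)-2-(hydroxymethyl)-2,3-dihydro-1,4-benzodioxine-6-carbaldehyde, via triol aldehyde 12 (not isolated), via para-quinone methide 13 (not isolated)
Conditions: TFA/H2O (10:1), CH2Cl2 (high dilution), 0 °C → rt; aq. NaHCO3
Reagents that add atoms: water, O
Why: Aqueous trifluoroacetic acid should first strip the silyl ether and the dioxolane to give triol aldehyde 12, then protonate the C-11 hydroxyl of either epimer, and loss of water assisted by the ring E para-hydroxyl gives para-quinone methide 13 (in acid, its protonated form, the 4-hydroxy-3-methoxybenzyl cation). The ring B phenol O-3' adds to the exocyclic C-11 in an intramolecular oxa-Michael (1,6-conjugate) addition, the closest known reaction type being the acid-mediated cyclisation of β-aryl ether benzylic alcohols to trans-1,4-benzodioxane neolignans. Ring D closes in a 6-exo-trig mode, the only alternative (attack by the primary hydroxyl) being a disfavoured four-membered closure. The new C-11 centre is controlled by the untouched C-10 centre: the product is itself a 4-hydroxybenzyl aryl ether that re-ionises in the acid, so the addition is reversible and the mixture should drain into the trans isomer with aryl and hydroxymethyl groups both equatorial, which is 11S from 10S. The step needs trans over cis selectivity and ring closure faster than loss of H-10 from the cation or intermolecular arylation, and these are secured by the thermodynamic bias, the proximity of O-3' to C-11, high dilution and low temperature. C-10 bears no acidic hydrogen and is never ionised, so the absolute configuration set in step 3 is carried through unchanged.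

Step 9
Reactants: 14 (2S,3S)-3-(4-hydroxy-3-methoxyphenyl)-2-(hydroxymethyl)-2,3-dihydro-1,4-benzodioxine-6-carbaldehyde
Product: 15 (2S,3S)-3-[4-(benzyloxy)-3-methoxyphenyl]-2-(hydroxymethyl)-2,3-dihydro-1,4-benzodioxine-6-carbaldehyde
Conditions: BnBr, K2CO3, DMF, rt
Reagents that add atoms: benzyl bromide, BrCc1ccccc1
Why: Williamson etherification selective for the phenol (far more acidic than the primary alcohol under K2CO3) caps the ring E hydroxyl so that the strongly basic steps 10 and 11 cannot reopen ring D through a phenoxide-driven quinone methide.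

Step 10
Reactants: 15 (2S,3S)-3-[4-(benzyloxy)-3-methoxyphenyl]-2-(hydroxymethyl)-2,3-dihydro-1,4-benzodioxine-6-carbaldehyde; 16 1-[2,4-bis(benzyloxy)-6-hydroxyphenyl]ethan-1-one
Product: 17 (E)-1-[2,4-bis(benzyloxy)-6-hydroxyphenyl]-3-{(2S,3S)-3-[4-(benzyloxy)-3-methoxyphenyl]-2-(hydroxymethyl)-2,3-dihydro-1,4-benzodioxin-6-yl}prop-2-en-1-one
Conditions: KOH, EtOH/THF, rt
Reagents that add atoms: none
Why: Claisen–Schmidt condensation, in which the acetophenone enolate adds to the non-enolisable aldehyde and dehydration gives the E-chalcone, while the chelated 2'-hydroxyl, the benzyl ethers and the ring D stereocentres (no acidic hydrogens) are untouched.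

Step 11
Reactants: 17 (E)-1-[2,4-bis(benzyloxy)-6-hydroxyphenyl]-3-{(2S,3S)-3-[4-(benzyloxy)-3-methoxyphenyl]-2-(hydroxymethyl)-2,3-dihydro-1,4-benzodioxin-6-yl}prop-2-en-1-one
Product: 19 5,7-bis(benzyloxy)-2-{(2S,3S)-3-[4-(benzyloxy)-3-methoxyphenyl]-2-(hydroxymethyl)-2,3-dihydro-1,4-benzodioxin-6-yl}-3-hydroxy-4H-chromen-4-one, via dihydroflavonol 18 (not isolated)
Conditions: H2O2 (30% aq.), NaOH, MeOH/THF, 0 °C → rt
Reagents that add atoms: hydrogen peroxide, OO
Why: Algar–Flynn–Oyamada oxidation, in which alkaline hydrogen peroxide oxygenates the enone α-carbon while the 2'-phenoxide closes ring C in a 6-endo sense and the resulting dihydroflavonol is dehydrogenated in the same medium, an outcome favoured by the electron-rich 3,4-dioxygenated ring B.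

Step 12
Reactants: 19 5,7-bis(benzyloxy)-2-{(2S,3S)-3-[4-(benzyloxy)-3-methoxyphenyl]-2-(hydroxymethyl)-2,3-dihydro-1,4-benzodioxin-6-yl}-3-hydroxy-4H-chromen-4-one
Product: 20 2,3-dehydrosilybin B
Conditions: H2 (1 atm), Pd/C, THF/MeOH, rt
Reagents that add atoms: none
Why: Hydrogenolysis removes the three phenolic benzyl ethers under neutral conditions that should leave the flavonol double bond, the cyclic benzylic ether of ring D and both stereocentres intact, giving the target.

Compound list
1 | methyl (R)-2,2-dimethyl-1,3-dioxolane-4-carboxylate | COC(=O)[C@H]1COC(C)(C)O1 | starting material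
2 | methyl (R)-2,3-dihydroxypropanoate | COC(=O)[C@H](O)CO | intermediate
3 | methyl (R)-3-[(tert-butyldimethylsilyl)oxy]-2-hydroxypropanoate | COC(=O)[C@H](O)CO[Si](C)(C)C(C)(C)C | intermediate
4 | 3-(benzyloxy)-4-hydroxybenzaldehyde | O=Cc1ccc(O)c(OCc2ccccc2)c1 | starting material
5 | methyl (S)-2-[2-(benzyloxy)-4-formylphenoxy]-3-[(tert-butyldimethylsilyl)oxy]propanoate | COC(=O)[C@@H](Oc1ccc(C=O)cc1OCc1ccccc1)CO[Si](C)(C)C(C)(C)C | intermediate
6 | methyl (S)-2-[2-(benzyloxy)-4-(1,3-dioxolan-2-yl)phenoxy]-3-[(tert-butyldimethylsilyl)oxy]propanoate | COC(=O)[C@@H](Oc1ccc(C2OCCO2)cc1OCc1ccccc1)CO[Si](C)(C)C(C)(C)C | intermediate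
7 | (S)-2-[2-(benzyloxy)-4-(1,3-dioxolan-2-yl)phenoxy]-3-[(tert-butyldimethylsilyl)oxy]propanal | O=C[C@@H](Oc1ccc(C2OCCO2)cc1OCc1ccccc1)CO[Si](C)(C)C(C)(C)C | intermediate
8 | 1-(benzyloxy)-4-bromo-2-methoxybenzene | COc1cc(Br)ccc1OCc1ccccc1 | starting material
9 | [4-(benzyloxy)-3-methoxyphenyl]magnesium bromide | COc1cc([Mg]Br)ccc1OCc1ccccc1 | intermediate (not isolated)
10 | (2S)-2-[2-(benzyloxy)-4-(1,3-dioxolan-2-yl)phenoxy]-1-[4-(benzyloxy)-3-methoxyphenyl]-3-[(tert-butyldimethylsilyl)oxy]propan-1-ol (both C-1 epimers) | COc1cc(C(O)[C@@H](Oc2ccc(C3OCCO3)cc2OCc2ccccc2)CO[Si](C)(C)C(C)(C)C)ccc1OCc1ccccc1 | intermediate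
11 | (2S)-3-[(tert-butyldimethylsilyl)oxy]-2-[4-(1,3-dioxolan-2-yl)-2-hydroxyphenoxy]-1-(4-hydroxy-3-methoxyphenyl)propan-1-ol (both C-1 epimers) | COc1cc(C(O)[C@@H](Oc2ccc(C3OCCO3)cc2O)CO[Si](C)(C)C(C)(C)C)ccc1O | intermediate
12 | 4-{[(2S)-1,3-dihydroxy-1-(4-hydroxy-3-methoxyphenyl)propan-2-yl]oxy}-3-hydroxybenzaldehyde (both C-1 epimers) | COc1cc(C(O)[C@H](CO)Oc2ccc(C=O)cc2O)ccc1O | intermediate (not isolated)
13 | 3-hydroxy-4-{[(2R)-1-hydroxy-3-(3-methoxy-4-oxocyclohexa-2,5-dien-1-ylidene)propan-2-yl]oxy}benzaldehyde (C-10 geometry unchanged; the descriptor changes only by priority) | COC1=CC(=C[C@H](CO)Oc2ccc(C=O)cc2O)C=CC1=O | intermediate (not isolated)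
14 | (2S,3S)-3-(4-hydroxy-3-methoxyphenyl)-2-(hydroxymethyl)-2,3-dihydro-1,4-benzodioxine-6-carbaldehyde | COc1cc([C@@H]2Oc3cc(C=O)ccc3O[C@H]2CO)ccc1O | intermediate
15 | (2S,3S)-3-[4-(benzyloxy)-3-methoxyphenyl]-2-(hydroxymethyl)-2,3-dihydro-1,4-benzodioxine-6-carbaldehyde | COc1cc([C@@H]2Oc3cc(C=O)ccc3O[C@H]2CO)ccc1OCc1ccccc1 | intermediate
16 | 1-[2,4-bis(benzyloxy)-6-hydroxyphenyl]ethan-1-one | CC(=O)c1c(O)cc(OCc2ccccc2)cc1OCc1ccccc1 | starting material
17 | (E)-1-[2,4-bis(benzyloxy)-6-hydroxyphenyl]-3-{(2S,3S)-3-[4-(benzyloxy)-3-methoxyphenyl]-2-(hydroxymethyl)-2,3-dihydro-1,4-benzodioxin-6-yl}prop-2-en-1-one | COc1cc([C@@H]2Oc3cc(/C=C/C(=O)c4c(O)cc(OCc5ccccc5)cc4OCc4ccccc4)ccc3O[C@H]2CO)ccc1OCc1ccccc1 | intermediate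
18 | 5,7-bis(benzyloxy)-2-{(2S,3S)-3-[4-(benzyloxy)-3-methoxyphenyl]-2-(hydroxymethyl)-2,3-dihydro-1,4-benzodioxin-6-yl}-3-hydroxy-2,3-dihydro-4H-chromen-4-one (C-2 and C-3 unassigned) | COc1cc([C@@H]2Oc3cc(C4Oc5cc(OCc6ccccc6)cc(OCc6ccccc6)c5C(=O)C4O)ccc3O[C@H]2CO)ccc1OCc1ccccc1 | intermediate (not isolated)
19 | 5,7-bis(benzyloxy)-2-{(2S,3S)-3-[4-(benzyloxy)-3-methoxyphenyl]-2-(hydroxymethyl)-2,3-dihydro-1,4-benzodioxin-6-yl}-3-hydroxy-4H-chromen-4-one | COc1cc([C@@H]2Oc3cc(-c4oc5cc(OCc6ccccc6)cc(OCc6ccccc6)c5c(=O)c4O)ccc3O[C@H]2CO)ccc1OCc1ccccc1 | intermediate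
20 | 2,3-dehydrosilybin B, 3,5,7-trihydroxy-2-[(2S,3S)-3-(4-hydroxy-3-methoxyphenyl)-2-(hydroxymethyl)-2,3-dihydro-1,4-benzodioxin-6-yl]-4H-chromen-4-one | COc1cc([C@@H]2Oc3cc(-c4oc5cc(O)cc(O)c5c(=O)c4O)ccc3O[C@H]2CO)ccc1O | target

Total step count: 12. Longest linear sequence: 12 steps (1 to 20); 4, 8 and 16 enter as purchased building blocks.

Steps most likely to fail

Step 8. The benzylic cation may lose H-10 instead of being captured (an enol ether pathway that destroys C-10), cis-to-trans equilibration may stall, or the cation may arylate a second molecule. The fallback separates unmasking from ring closure and generates the quinone methide without acid. It sets out from 11: buffered hydrolysis (AcOH/THF/H2O, rt), which should not ionise C-11, would give triol aldehyde 12 as an isolated compound. Bromotrimethylsilane in CH2Cl2 at 0 °C would convert its benzylic hydroxyl into the benzylic bromide F1. Shaking with aqueous NaHCO3 should eliminate HBr to give quinone methide 13, to which the phenoxide O-3' adds. A catalytic amount of K2CO3 would then equilibrate any cis isomer through the quinone methide phenolate. The route is rejoined at 14.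

Step 11. Five-membered closure of the 2'-phenoxide onto the α-carbon may compete and divert material to the aurone, a pathway favoured by the 6'-benzyloxy substituent. The fallback separates ring closure from C-3 oxygenation and sets out from 17. Oxidative cyclisation with catalytic I2 in DMSO at 120 °C would give the flavone F2. Epoxidation of its C-2/C-3 double bond with dimethyldioxirane in acetone/CH2Cl2 at 0 °C, followed by opening with catalytic p-TsOH, should give the flavonol. The route is rejoined at 19.

Step 5. Over-reduction to the primary alcohol, or enolisation of the α-aryloxy aldehyde during isolation and Grignard addition, may erode C-10, the only centre that steers the route. The fallback avoids the aldehyde and sets out from 6. Treatment with MeNH(OMe)·HCl and i-PrMgCl in THF at −20 °C would give the Weinreb amide F3. Addition of arylmagnesium bromide 9 should stop at the chelated adduct and give the aryl ketone F4 on work-up. Reduction with NaBH4 in MeOH/THF at −20 °C would give the carbinol as an epimer mixture, which step 8 tolerates. The route is rejoined at 10, bypassing 7.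

Further compounds
F1 | step 8 | 4-{[(2S)-1-bromo-3-hydroxy-1-(4-hydroxy-3-methoxyphenyl)propan-2-yl]oxy}-3-hydroxybenzaldehyde (both C-1 epimers) | COc1cc(C(Br)[C@H](CO)Oc2ccc(C=O)cc2O)ccc1O
F2 | step 11 | 5,7-bis(benzyloxy)-2-{(2S,3S)-3-[4-(benzyloxy)-3-methoxyphenyl]-2-(hydroxymethyl)-2,3-dihydro-1,4-benzodioxin-6-yl}-4H-chromen-4-one | COc1cc([C@@H]2Oc3cc(-c4cc(=O)c5c(OCc6ccccc6)cc(OCc6ccccc6)cc5o4)ccc3O[C@H]2CO)ccc1OCc1ccccc1
F3 | step 5 | (S)-2-[2-(benzyloxy)-4-(1,3-dioxolan-2-yl)phenoxy]-3-[(tert-butyldimethylsilyl)oxy]-N-methoxy-N-methylpropanamide | CON(C)C(=O)[C@@H](Oc1ccc(C2OCCO2)cc1OCc1ccccc1)CO[Si](C)(C)C(C)(C)C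
F4 | step 5 | (S)-2-[2-(benzyloxy)-4-(1,3-dioxolan-2-yl)phenoxy]-1-[4-(benzyloxy)-3-methoxyphenyl]-3-[(tert-butyldimethylsilyl)oxy]propan-1-one | COc1cc(C(=O)[C@@H](Oc2ccc(C3OCCO3)cc2OCc2ccccc2)CO[Si](C)(C)C(C)(C)C)ccc1OCc1ccccc1
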